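**Strategy.** The quinone ring is disconnected at the bond between carbonyl carbon C1 and hydroxylated carbon C2. The key step exploits the 1,2,4-trioxygenation of the six-membered ring (C1=O, C2–OH, C4=O). A squarate-derived 4-hydroxy-4-(2-benzyloxyalkenyl)cyclobutenone opens its strained four-membered ring on heating to a dienylketene. Its ketene carbon (future C1) closes onto the benzyloxy-bearing alkene terminus (future C2) by 6π-electrocyclisation, and oxidation in the same flask gives the fully substituted quinone. The precursor arises by adding a 2-benzyloxyvinyllithium carrying the (R)-silyloxytridecyl chain to methyl semisquarate; all alkene and carbinol isomers converge. Silyl-to-acetate exchange and debenzylation finish the synthesis.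

Key step: step 7

Remark: ring numbering is C1 (C=O next to C–OH), C2 (C–OH), C3 (side chain), C4 (C=O), C5 (OMe), C6 (H). The enol ether geometry in 4, 6, 10 and 11, the bromine-bearing centres of 5 and the carbinol centre of 11 are not controlled and need not be, because step 7 erases them; their SMILES carry only the (R) side-chain centre, which is bought with the commercial ester 1 and never touched.

**Step 1**
Reactants: 1 methyl (3R)-3-hydroxytetradecanoate
Product: 2 methyl (3R)-3-[(tert-butyldimethylsilyl)oxy]tetradecanoate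
Conditions: TBSCl, imidazole, DMF, rt
Reagents that add atoms: tert-butyldimethylsilyl chloride, CC(C)(C)[Si](C)(C)Cl
Why: Imidazole-promoted silyl ether formation on a secondary alcohol; the C3 stereocentre, which becomes the acetoxy-bearing carbon of the target, is not touched.

**Step 2**
Reactants: 2 methyl (3R)-3-[(tert-butyldimethylsilyl)oxy]tetradecanoate
Product: 3 (3R)-3-[(tert-butyldimethylsilyl)oxy]tetradecanal
Conditions: i-Bu2AlH (1.05 equiv), CH2Cl2, −78 °C; aq. KNaC4H4O6 (potassium sodium tartrate)
Reagents that add atoms: none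
Why: Partial ester reduction by i-Bu2AlH at −78 °C should stop at the aluminium hemiacetal, which releases the aldehyde on work-up; the β-silyloxy centre cannot epimerise.

**Step 3**
Reactants: 3 (3R)-3-[(tert-butyldimethylsilyl)oxy]tetradecanal
Product: 4 tert-butyl{[(4R)-1-(benzyloxy)pentadec-1-en-4-yl]oxy}dimethylsilane (E/Z mixture)
Conditions: BnOCH2PPh3Cl, KN(SiMe3)2, THF, −78 → 0 °C; then 3, −78 °C → rt
Reagents that add atoms: (benzyloxymethyl)triphenylphosphonium chloride, [Cl-].c1ccccc1COC[P+](c1ccccc1)(c1ccccc1)c1ccccc1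
Why: Wittig alkoxymethylenation with the non-stabilised benzyloxymethylene ylide should convert the aldehyde into the benzyl enol ether; the E/Z ratio is irrelevant because step 7 erases the geometry.

**Step 4**
Reactants: 4 tert-butyl{[(4R)-1-(benzyloxy)pentadec-1-en-4-yl]oxy}dimethylsilane
Product: 6 tert-butyl{[(4R)-1-(benzyloxy)-2-bromopentadec-1-en-4-yl]oxy}dimethylsilane (E/Z mixture), via 1,2-dibromide 5 (not isolated)
Conditions: Br2, CH2Cl2, −78 °C; then Et3N, −78 °C → rt
Reagents that add atoms: bromine, BrBr
Why: Bromination–dehydrobromination of an enol ether (the method used for 5-bromo-3,4-dihydro-2H-pyran): bromine adds across the electron-rich alkene, then the anomeric bromide of 5 leaves with the adjacent C–H under amine base, keeping bromine on the former β-carbon.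

**Step 5**
Reactants: 7 dimethyl squarate (3,4-dimethoxycyclobut-3-ene-1,2-dione)
Product: 9 3-methoxycyclobut-3-ene-1,2-dione (methyl semisquarate), via 4-hydroxy-2,3-dimethoxycyclobut-2-en-1-one 8 (not isolated)
Conditions: LiAlH(Ot-Bu)3, THF, −78 → 0 °C, aq. work-up; then conc. HCl (cat.), CH2Cl2, rt
Reagents that add atoms: water, O (its oxygen becomes the new carbonyl oxygen; the carbinol oxygen of 8 leaves as water)
Why: The hindered hydride should reduce one squarate carbonyl once (1,2-reduction); acid then ionises the allylic carbinol and hydrolyses the vinylogous oxocarbenium with loss of methanol, the established two-stage conversion of a dialkyl squarate into an alkyl semisquarate.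

**Step 6**
Reactants: 6 tert-butyl{[(4R)-1-(benzyloxy)-2-bromopentadec-1-en-4-yl]oxy}dimethylsilane; 9 3-methoxycyclobut-3-ene-1,2-dione
Product: 11 4-{(4R)-1-(benzyloxy)-4-[(tert-butyldimethylsilyl)oxy]pentadec-1-en-2-yl}-4-hydroxy-3-methoxycyclobut-2-en-1-one (isomer mixture), via vinyllithium 10 (not isolated)
Conditions: t-BuLi (2 equiv), THF, −78 °C; then cannulated into 9, THF, −78 °C; aq. NH4Cl
Reagents that add atoms: none
Why: Bromine–lithium exchange gives the 2-alkoxyvinyllithium, which should add 1,2 to the more electrophilic carbonyl of 9 (the one next to C–OMe, not part of the vinylogous ester), as in standard organolithium additions to alkoxycyclobutenediones; the new carbinol centre is uncontrolled and is destroyed in step 7.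

**Step 7**
Reactants: 11 4-{(4R)-1-(benzyloxy)-4-[(tert-butyldimethylsilyl)oxy]pentadec-1-en-2-yl}-4-hydroxy-3-methoxycyclobut-2-en-1-one
Product: 15 2-(benzyloxy)-3-{(2R)-2-[(tert-butyldimethylsilyl)oxy]tridecyl}-5-methoxy-1,4-benzoquinone, via dienylketene 12 (not isolated), via cyclohexadienone 13 (not isolated), via hydroquinone 14 (not isolated)
Conditions: PhMe (dilute, degassed, acid-free glassware), 110 °C; then Ag2O, rt
Reagents that add atoms: none
Why: Heating opens the strained cyclobutenone by 4π-conrotatory cleavage of the C(=O)–C(OH) σ-bond with the hydroxyl rotating outward, which places the alkenyl group cis to the ketene in 12; thermal 6π-disrotatory electrocyclisation then joins the ketene carbon to the benzyloxy-bearing alkene terminus (the C1–C2 bond of the quinone) to give cyclohexadienone 13, which enolises to hydroquinone 14 and is oxidised by Ag2O to 15. The closest known reaction type is the thermal ring expansion of 4-alkenyl- and 4-aryl-4-hydroxycyclobutenones to hydroquinones (Moore rearrangement), which tolerates heteroatom-substituted termini such as those of heteroaryl carbinols. The only ring closed is the six-membered carbocycle, by pericyclic 6π closure driven by release of cyclobutene strain and by aromatisation. The sp3 carbon created in 13 is transient and is erased on enolisation, and the remote side-chain stereocentre is untouched. The step needs the outward torquoselectivity of the hydroxyl, an electronic preference of donor substituents that the substrate itself provides, and the substituent pattern fixed by the regioselective addition of step 6; both enol ether geometries and both carbinol epimers should funnel into the same product. Dilute, acid-free conditions should suppress lactonisation of 12 and ionisation of the carbinol.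

**Step 8**
Reactants: 15 2-(benzyloxy)-3-{(2R)-2-[(tert-butyldimethylsilyl)oxy]tridecyl}-5-methoxy-1,4-benzoquinone
Product: 16 2-(benzyloxy)-3-[(2R)-2-hydroxytridecyl]-5-methoxy-1,4-benzoquinone
Conditions: HF·pyridine, THF–pyridine, 0 °C → rt
Reagents that add atoms: none
Why: Fluoride-mediated silyl ether cleavage under buffered conditions should leave both vinylogous ester groups of the quinone intact, and no bond to the stereocentre is broken.

**Step 9**
Reactants: 16 2-(benzyloxy)-3-[(2R)-2-hydroxytridecyl]-5-methoxy-1,4-benzoquinone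
Product: 17 (2R)-1-[2-(benzyloxy)-5-methoxy-3,6-dioxocyclohexa-1,4-dien-1-yl]tridecan-2-yl acetate
Conditions: Ac2O, pyridine, DMAP (cat.), CH2Cl2, 0 °C → rt
Reagents that add atoms: acetic anhydride, CC(=O)OC(C)=O
Why: DMAP-catalysed acylation of the secondary alcohol proceeds with retention (only the O–H bond changes) and should outrun any attack of the hydroxyl on the alkoxyquinone.

**Step 10**
Reactants: 17 (2R)-1-[2-(benzyloxy)-5-methoxy-3,6-dioxocyclohexa-1,4-dien-1-yl]tridecan-2-yl acetate
Product: 19 (2R)-1-(2-hydroxy-5-methoxy-3,6-dioxocyclohexa-1,4-dien-1-yl)tridecan-2-yl acetate (target), via benzenetriol 18 (not isolated)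
Conditions: H2 (1 atm), Pd/C, EtOAc, rt; filter; then air (O2), rt
Reagents that add atoms: none
Why: Hydrogen over Pd/C should first reduce the quinone to the hydroquinone and then cleave the resulting aryl benzyl ether (hydrogenolysis); the 1,2,4-benzenetriol autoxidises in air to the 2-hydroxy-1,4-quinone, while acetate, methyl ether and stereocentre are inert.

**Compound list**

1 | methyl (3R)-3-hydroxytetradecanoate | CCCCCCCCCCC[C@H](CC(=O)OC)O | starting material
2 | methyl (3R)-3-[(tert-butyldimethylsilyl)oxy]tetradecanoate | CCCCCCCCCCC[C@H](CC(=O)OC)O[Si](C)(C)C(C)(C)C | intermediate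
3 | (3R)-3-[(tert-butyldimethylsilyl)oxy]tetradecanal | CCCCCCCCCCC[C@H](CC=O)O[Si](C)(C)C(C)(C)C | intermediate
4 | tert-butyl{[(4R)-1-(benzyloxy)pentadec-1-en-4-yl]oxy}dimethylsilane (E/Z mixture) | CCCCCCCCCCC[C@H](CC=COCc1ccccc1)O[Si](C)(C)C(C)(C)C | intermediate
5 | tert-butyl{[(4R)-1-(benzyloxy)-1,2-dibromopentadecan-4-yl]oxy}dimethylsilane (diastereomer mixture) | CCCCCCCCCCC[C@H](CC(Br)C(Br)OCc1ccccc1)O[Si](C)(C)C(C)(C)C | intermediate (not isolated)
6 | tert-butyl{[(4R)-1-(benzyloxy)-2-bromopentadec-1-en-4-yl]oxy}dimethylsilane (E/Z mixture) | CCCCCCCCCCC[C@H](CC(Br)=COCc1ccccc1)O[Si](C)(C)C(C)(C)C | intermediate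
7 | dimethyl squarate (3,4-dimethoxycyclobut-3-ene-1,2-dione) | COC1=C(OC)C(=O)C1=O | starting material
8 | 4-hydroxy-2,3-dimethoxycyclobut-2-en-1-one | COC1=C(OC)C(=O)C1O | intermediate (not isolated)
9 | 3-methoxycyclobut-3-ene-1,2-dione (methyl semisquarate) | COC1=CC(=O)C1=O | intermediate
10 | {(4R)-1-(benzyloxy)-4-[(tert-butyldimethylsilyl)oxy]pentadec-1-en-2-yl}lithium | CCCCCCCCCCC[C@H](CC([Li])=COCc1ccccc1)O[Si](C)(C)C(C)(C)C | intermediate (not isolated)
11 | 4-{(4R)-1-(benzyloxy)-4-[(tert-butyldimethylsilyl)oxy]pentadec-1-en-2-yl}-4-hydroxy-3-methoxycyclobut-2-en-1-one (isomer mixture) | CCCCCCCCCCC[C@H](CC(=COCc1ccccc1)C1(O)C(OC)=CC1=O)O[Si](C)(C)C(C)(C)C | intermediate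
12 | (7R)-5-[(benzyloxy)methylidene]-7-[(tert-butyldimethylsilyl)oxy]-4-hydroxy-3-methoxyoctadeca-1,3-dien-1-one (dienylketene, alkenyl cis to ketene) | CCCCCCCCCCC[C@H](CC(=COCc1ccccc1)\C(O)=C(OC)/C=C=O)O[Si](C)(C)C(C)(C)C | intermediate (not isolated)
13 | 6-(benzyloxy)-5-{(2R)-2-[(tert-butyldimethylsilyl)oxy]tridecyl}-4-hydroxy-3-methoxycyclohexa-2,4-dien-1-one | CCCCCCCCCCC[C@H](CC1=C(O)C(OC)=CC(=O)C1OCc1ccccc1)O[Si](C)(C)C(C)(C)C | intermediate (not isolated)
14 | 2-(benzyloxy)-3-{(2R)-2-[(tert-butyldimethylsilyl)oxy]tridecyl}-5-methoxybenzene-1,4-diol | CCCCCCCCCCC[C@H](Cc1c(O)c(OC)cc(O)c1OCc1ccccc1)O[Si](C)(C)C(C)(C)C | intermediate (not isolated)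
15 | 2-(benzyloxy)-3-{(2R)-2-[(tert-butyldimethylsilyl)oxy]tridecyl}-5-methoxy-1,4-benzoquinone | CCCCCCCCCCC[C@H](CC1=C(OCc2ccccc2)C(=O)C=C(OC)C1=O)O[Si](C)(C)C(C)(C)C | intermediate
16 | 2-(benzyloxy)-3-[(2R)-2-hydroxytridecyl]-5-methoxy-1,4-benzoquinone | CCCCCCCCCCC[C@H](CC1=C(OCc2ccccc2)C(=O)C=C(OC)C1=O)O | intermediate
17 | (2R)-1-[2-(benzyloxy)-5-methoxy-3,6-dioxocyclohexa-1,4-dien-1-yl]tridecan-2-yl acetate | CCCCCCCCCCC[C@H](CC1=C(OCc2ccccc2)C(=O)C=C(OC)C1=O)OC(C)=O | intermediate
18 | (2R)-1-(2,3,6-trihydroxy-5-methoxyphenyl)tridecan-2-yl acetate | CCCCCCCCCCC[C@H](Cc1c(O)c(O)cc(OC)c1O)OC(C)=O | intermediate (not isolated)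
19 | (2R)-1-(2-hydroxy-5-methoxy-3,6-dioxocyclohexa-1,4-dien-1-yl)tridecan-2-yl acetate | CCCCCCCCCCC[C@H](CC1=C(O)C(=O)C=C(OC)C1=O)OC(C)=O | target

**Step count.** Total: 10 steps. Longest linear sequence: 9 steps (steps 1–4 and 6–10 from 1); step 5 is a one-step side branch from 7.

**Steps most likely to fail**

Step 7. The hydroxy-dienylketene may be diverted before electrocyclisation, by lactonisation of the enol hydroxyl onto the ketene carbon or by acid-triggered ionisation of the carbinol/enol ether array. Closure may also be slow for the isomer whose benzyloxy group points inward. The fallback sets out from 11 and keeps the same ring-forming bond but masks the carbinol. Compound 11 is silylated (Me3SiCl, imidazole, DMF) to the 4-(trimethylsilyloxy)cyclobutenone F1, which has no free hydroxyl to lactonise and is less prone to ionisation. Thermolysis of F1 in toluene at 110 °C should give the mono-silylated hydroquinone F2. Brief methanolysis (K2CO3, MeOH) then returns the route to 14, which is oxidised with Ag2O to 15 as in step 7.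

Step 6. The vinyllithium may decompose by β-elimination of lithium benzyloxide (isomer with lithium anti to oxygen) or by benzylic deprotonation and Wittig rearrangement under t-BuLi. Conjugate addition at the unsubstituted ring CH of 9 may also compete. The fallback sets out from 4 and replaces the organolithium by a less basic Grignard reagent. Compound 4 is iodinated at the enol ether β-carbon (N-iodosuccinimide, AgNO3 cat., MeCN, the 2-iodoglycal protocol) to the vinyl iodide F3. Iodine–magnesium exchange (i-PrMgCl·LiCl, THF, −40 °C) gives the alkenylmagnesium chloride F4, which is added to 9 at −78 °C and returns to the route at 11.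

Step 4. The α-bromo ether intermediate may hydrolyse or oligomerise, HBr may be lost in the wrong direction, or adventitious HBr may cleave the silyl ether. The fallback sets out from 4 and replaces HBr loss by loss of an alcohol from a stable acetal. Bromo-acetalisation of 4 (N-bromosuccinimide, BnOH, CH2Cl2, −20 °C) gives the purifiable bromo dibenzyl acetal F5. Elimination of one benzyloxy group with Me3SiOTf and i-Pr2NEt (CH2Cl2, 0 °C, acetal-to-enol-ether conversion) returns to the route at 6.

**Further compounds**

F1 | step 7 | 4-{(4R)-1-(benzyloxy)-4-[(tert-butyldimethylsilyl)oxy]pentadec-1-en-2-yl}-3-methoxy-4-[(trimethylsilyl)oxy]cyclobut-2-en-1-one | CCCCCCCCCCC[C@H](CC(=COCc1ccccc1)C1(O[Si](C)(C)C)C(OC)=CC1=O)O[Si](C)(C)C(C)(C)C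
F2 | step 7 | 2-(benzyloxy)-3-{(2R)-2-[(tert-butyldimethylsilyl)oxy]tridecyl}-5-methoxy-4-[(trimethylsilyl)oxy]phenol | CCCCCCCCCCC[C@H](Cc1c(O[Si](C)(C)C)c(OC)cc(O)c1OCc1ccccc1)O[Si](C)(C)C(C)(C)C
F3 | step 6 | tert-butyl{[(4R)-1-(benzyloxy)-2-iodopentadec-1-en-4-yl]oxy}dimethylsilane | CCCCCCCCCCC[C@H](CC(I)=COCc1ccccc1)O[Si](C)(C)C(C)(C)C
F4 | step 6 | {(4R)-1-(benzyloxy)-4-[(tert-butyldimethylsilyl)oxy]pentadec-1-en-2-yl}magnesium chloride | CCCCCCCCCCC[C@H](CC([Mg]Cl)=COCc1ccccc1)O[Si](C)(C)C(C)(C)C
F5 | step 4 | tert-butyl{[(4R)-1,1-bis(benzyloxy)-2-bromopentadecan-4-yl]oxy}dimethylsilane | CCCCCCCCCCC[C@H](CC(Br)C(OCc1ccccc1)OCc1ccccc1)O[Si](C)(C)C(C)(C)C
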